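**Strategy.** The route rests on building ring B last, from the C2 substituent of a finished chroman. Ring B is a benzene ring whose C1', bonded to C2, sits between the oxygen-bearing C2' and C6'; a vinylketene–ynol ether benzannulation gives exactly this 2-substituted resorcinol. In one operation, heating cyclobutenone with a C2 silyloxyalkyne forms the C1'–C6' and C2'–C3' bonds, closes ring B and leaves one free and one silylated phenol. The precursor is a cis-(2R,4R)-4-silyloxychroman with ring A fully substituted (5-OMe, fused dimethylpyran, 8-prenyl) and a triisopropylsilyloxyethynyl group at C2; C4 is a masked ketone that later closes the hemiketal bridge.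

Key step: step 11

Remark: flavan numbering is used in the text (O1, C2, C3, C4; ring A C5–C8; ring B C1'–C6', with C2' arriving as the silyloxy carbon and C6' as the new phenol carbon). In the systematic names of the tricyclic compounds, flavan C8 is C10. Acetophenone positions in steps 1–4 are counted from the acetyl-bearing carbon.

Remark: the stereodescriptors of target, silyloxyalkyne and benzannulation product were checked against each other and agree (all 2R; the silyl ethers are 2R,4R, cis), so no structure needed correction.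

Assumption: RuCl[(R,R)-TsDPEN](p-cymene) is taken to give the 4R alcohol, as it does with simple chroman-4-ones; if the sense were reversed for this substrate, the mirror-image catalyst would be used.

**Step 1**
Reactants: 1 1-(2,4-dihydroxy-6-methoxyphenyl)ethanone; 2 3-chloro-3-methylbut-1-yne
Product: 3 1-[2-hydroxy-6-methoxy-4-(2-methylbut-3-yn-2-yloxy)phenyl]ethanone
Conditions: K2CO3, KI, CuI (cat.), acetone, 55 °C
Reagents that add atoms: none
Why: Williamson-type O-alkylation with the tertiary propargylic chloride under CuI catalysis should occur only at the 4-OH, because the 2-OH is held in a hydrogen bond to the acetyl group; no stereocentre is formed.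

**Step 2**
Reactants: 3 1-[2-hydroxy-6-methoxy-4-(2-methylbut-3-yn-2-yloxy)phenyl]ethanone
Product: 4 1-[2-hydroxy-6-methoxy-4-(2-methylbut-3-en-2-yloxy)phenyl]ethanone
Conditions: H2 (1 atm), Pd/CaCO3 poisoned with Pb(OAc)2 (Lindlar), quinoline, EtOAc, rt
Reagents that add atoms: none
Why: Lindlar semihydrogenation should stop at the terminal alkene and leave the aryl ketone untouched.

**Step 3**
Reactants: 4 1-[2-hydroxy-6-methoxy-4-(2-methylbut-3-en-2-yloxy)phenyl]ethanone
Product: 6 1-[2,4-dihydroxy-6-methoxy-3-(3-methylbut-2-en-1-yl)phenyl]ethanone, via ortho-dienone 5 (not isolated)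
Conditions: PhNEt2, 120 °C
Reagents that add atoms: none
Why: Aromatic Claisen rearrangement of the 1,1-dimethylallyl ether goes through a chair [3,3] shift to dienone 5, which enolises to the C-prenyl phenol; the chelated 2-hydroxy ketone localises double-bond character in the C3–C4 bond and should direct the shift to C3, between the two oxygens, any C5 isomer being removed by chromatography.

**Step 4**
Reactants: 6 1-[2,4-dihydroxy-6-methoxy-3-(3-methylbut-2-en-1-yl)phenyl]ethanone; 7 3-methylbut-2-enal
Product: 9 1-[7-hydroxy-5-methoxy-2,2-dimethyl-8-(3-methylbut-2-en-1-yl)-2H-chromen-6-yl]ethanone, via ortho-quinone methide 8 (not isolated)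
Conditions: ethylenediammonium diacetate (10 mol%), xylene, 140 °C
Reagents that add atoms: none
Why: Knoevenagel-type condensation of the enal at C5, the only unsubstituted ring carbon, gives quinone methide 8, which closes onto the neighbouring 4-oxygen by oxa-six-electron electrocyclisation (formal [3+3] chromene annulation), so only the linear dimethylpyran can form.

**Step 5**
Reactants: 9 1-[7-hydroxy-5-methoxy-2,2-dimethyl-8-(3-methylbut-2-en-1-yl)-2H-chromen-6-yl]ethanone; 10 diethyl oxalate
Product: 12 ethyl 5-methoxy-8,8-dimethyl-10-(3-methylbut-2-en-1-yl)-4-oxo-4H,8H-pyrano[3,2-g]chromene-2-carboxylate, via diketo ester 11 (not isolated)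
Conditions: NaOEt (4 equiv), EtOH, 70 °C; then conc. HCl to pH 1, 60 °C, short
Reagents that add atoms: none
Why: Crossed Claisen condensation of the acetyl enolate with the non-enolisable oxalate gives diketo ester 11, whose phenol adds to the ketone and loses water under acid (classical chromone-2-carboxylate synthesis); the acid treatment is kept brief so that the prenyl group next to the phenol does not cyclise.

**Step 6**
Reactants: 12 ethyl 5-methoxy-8,8-dimethyl-10-(3-methylbut-2-en-1-yl)-4-oxo-4H,8H-pyrano[3,2-g]chromene-2-carboxylate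
Product: 14 ethyl (2R,4R)-4-hydroxy-5-methoxy-8,8-dimethyl-10-(3-methylbut-2-en-1-yl)-3,4-dihydro-2H,8H-pyrano[3,2-g]chromene-2-carboxylate, via chromanone ester 13 (not isolated)
Conditions: RuCl[(R,R)-TsDPEN](p-cymene) (3 mol%), HCO2H, Et3N (excess), MeCN, 40 °C
Reagents that add atoms: none
Why: Noyori–Ikariya asymmetric transfer hydrogenation: Ru–H first reduces the doubly activated C2=C3 bond to chromanone 13, which epimerises at C2 under the amine by reversible ring opening (retro-oxa-Michael), and the ketone is then reduced under dynamic kinetic resolution, the (R,R) ligand setting C4 as R through the usual aryl-ketone transition state and the faster-reacting C2 epimer giving the 2,4-cis alcohol, hence 2R; the prenyl and chromene alkenes are inert to this hydride source.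

**Step 7**
Reactants: 14 ethyl (2R,4R)-4-hydroxy-5-methoxy-8,8-dimethyl-10-(3-methylbut-2-en-1-yl)-3,4-dihydro-2H,8H-pyrano[3,2-g]chromene-2-carboxylate
Product: 15 ethyl (2R,4R)-4-{[tert-butyl(dimethyl)silyl]oxy}-5-methoxy-8,8-dimethyl-10-(3-methylbut-2-en-1-yl)-3,4-dihydro-2H,8H-pyrano[3,2-g]chromene-2-carboxylate
Conditions: TBSOTf, 2,6-lutidine, CH2Cl2, −78 → 0 °C
Reagents that add atoms: tert-butyldimethylsilyl trifluoromethanesulfonate, CC(C)(C)[Si](C)(C)OS(=O)(=O)C(F)(F)F
Why: Silylation of the hindered benzylic alcohol with the silyl triflate leaves both stereocentres untouched; the silyl ether masks the future ketone through the strongly basic homologation, and the C4 centre makes any later epimerisation at C2 show up as a separable diastereomer.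

**Step 8**
Reactants: 15 ethyl (2R,4R)-4-{[tert-butyl(dimethyl)silyl]oxy}-5-methoxy-8,8-dimethyl-10-(3-methylbut-2-en-1-yl)-3,4-dihydro-2H,8H-pyrano[3,2-g]chromene-2-carboxylate
Product: 18 tert-butyl{[(2R,4R)-5-methoxy-8,8-dimethyl-10-(3-methylbut-2-en-1-yl)-2-({[tri(propan-2-yl)silyl]oxy}ethynyl)-3,4-dihydro-2H,8H-pyrano[3,2-g]chromen-4-yl]oxy}dimethylsilane, via lithium dibromoenolate 16 (not isolated), via lithium ynolate 17 (not isolated)
Conditions: CH2Br2, LiTMP (2.2 equiv), THF, −78 °C; n-BuLi, −78 → 0 °C; TIPSOTf, −78 °C → rt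
Reagents that add atoms: dibromomethane, BrCBr; triisopropylsilyl trifluoromethanesulfonate, CC(C)[Si](OS(=O)(=O)C(F)(F)F)(C(C)C)C(C)C
Why: Kowalski ester homologation stopped at the ynolate: LiCHBr2 adds to the ester, enolate 16 undergoes bromine–lithium exchange and a 1,2-shift of the C2 carbon with loss of LiBr to ynolate 17 (migration with retention, so C2 stays R), and the bulky silyl triflate traps it on oxygen.

**Step 9**
Reactants: 19 3-oxocyclobutanecarboxylic acid
Product: 20 3-bromocyclobutan-1-one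
Conditions: HgO, Br2, MgSO4, CH2Cl2, reflux
Reagents that add atoms: bromine, BrBr
Why: Hunsdiecker-type bromodecarboxylation (Cristol–Firth variant) replaces the carboxyl group by bromine through the acyl hypobromite and a cyclobutyl radical.

**Step 10**
Reactants: 20 3-bromocyclobutan-1-one
Product: 21 cyclobut-2-en-1-one
Conditions: n-Bu3N, neat, rt, then distillation under reduced pressure into a cold trap
Reagents that add atoms: none
Why: E1cB-type dehydrobromination of the beta-bromo ketone by the tertiary amine gives the strained enone, which is distilled from the salt and kept cold in solution until use.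

**Step 11**
Reactants: 18 tert-butyl{[(2R,4R)-5-methoxy-8,8-dimethyl-10-(3-methylbut-2-en-1-yl)-2-({[tri(propan-2-yl)silyl]oxy}ethynyl)-3,4-dihydro-2H,8H-pyrano[3,2-g]chromen-4-yl]oxy}dimethylsilane; 21 cyclobut-2-en-1-one
Product: 26 2-[(2R,4R)-4-{[tert-butyl(dimethyl)silyl]oxy}-5-methoxy-8,8-dimethyl-10-(3-methylbut-2-en-1-yl)-3,4-dihydro-2H,8H-pyrano[3,2-g]chromen-2-yl]-3-{[tri(propan-2-yl)silyl]oxy}phenol, via vinylketene 22 (not isolated), via vinylcyclobutenone 23 (not isolated), via dienylketene 24 (not isolated), via cyclohexadienone 25 (not isolated)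
Conditions: 21 (3 equiv, added slowly in toluene), toluene, 80 °C then 110 °C, sealed tube
Reagents that add atoms: none
Why: Cyclobutenone 21 opens by a thermal four-electron electrocyclic reaction, driven by loss of ring strain, to vinylketene 22; the ynol ether then adds to the ketene C=C in a polarity-controlled [2+2] step in which its nucleophilic carbon, the one bonded to C2, attacks the ketene carbonyl carbon (new C1'–C6' bond) and the silyloxy carbon joins the ketene alpha carbon (new C2'–C3' bond), giving vinylcyclobutenone 23. Reversible four-electron opening of 23 gives dienylketene 24, and ring B closes by a thermal six-electron disrotatory electrocyclisation joining C5' to C6', after which dienone 25 tautomerises to the phenol. This is a Danheiser benzannulation of a cyclobutenone with a silyloxyalkyne, the established route to resorcinol monosilyl ethers. No stereocentre is created; C2 never becomes part of a reacting pi system and the medium is neutral and aprotic, so the 2R,4R configuration should be carried through. The selectivity that matters is regiochemical, the new phenol and the silyloxy group ending on the two carbons next to C1', and it is secured by the polarisation of the ynol ether; chemoselectivity rests on the ynol ether being far more nucleophilic toward the ketene than the prenyl and chromene alkenes, and slow addition of 21 limits its polymerisation and acylation of the product phenol by surplus ketene.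

**Step 12**
Reactants: 26 2-[(2R,4R)-4-{[tert-butyl(dimethyl)silyl]oxy}-5-methoxy-8,8-dimethyl-10-(3-methylbut-2-en-1-yl)-3,4-dihydro-2H,8H-pyrano[3,2-g]chromen-2-yl]-3-{[tri(propan-2-yl)silyl]oxy}phenol
Product: 27 2-[(2R,4R)-4-hydroxy-5-methoxy-8,8-dimethyl-10-(3-methylbut-2-en-1-yl)-3,4-dihydro-2H,8H-pyrano[3,2-g]chromen-2-yl]benzene-1,3-diol
Conditions: Bu4NF (4 equiv), AcOH (4 equiv), THF, 0 → 40 °C; neutral work-up, base-washed silica
Reagents that add atoms: none
Why: Fluoride cleaves the aryl and the secondary alkyl Si–O bonds (desilylation), while the acetic acid buffer keeps the phenols protonated so that neither ring opening at C2 through an ortho-quinone methide nor ionisation at C4 is encouraged; both stereocentres are retained and any trans isomer is separable here.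

**Step 13**
Reactants: 27 2-[(2R,4R)-4-hydroxy-5-methoxy-8,8-dimethyl-10-(3-methylbut-2-en-1-yl)-3,4-dihydro-2H,8H-pyrano[3,2-g]chromen-2-yl]benzene-1,3-diol
Product: 29 CNP0170313.2 (2R,4R bridged hemiketal), via keto diphenol 28 (not isolated)
Conditions: activated MnO2 (excess), CH2Cl2, rt
Reagents that add atoms: none
Why: Activated MnO2 should oxidise the electron-rich benzylic C4 alcohol selectively (benzylic alcohol oxidation) to ketone 28, which is captured at once by a ring B phenol as the six-membered bridging hemiketal; the bridge can only form on the face that carries ring B, so C4 follows from C2 and is R.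

**Compound list**

1 | 1-(2,4-dihydroxy-6-methoxyphenyl)ethanone | CC(=O)c1c(O)cc(O)cc1OC | starting material
2 | 3-chloro-3-methylbut-1-yne | C#CC(C)(C)Cl | starting material
3 | 1-[2-hydroxy-6-methoxy-4-(2-methylbut-3-yn-2-yloxy)phenyl]ethanone | CC(=O)c1c(O)cc(OC(C)(C)C#C)cc1OC | intermediate
4 | 1-[2-hydroxy-6-methoxy-4-(2-methylbut-3-en-2-yloxy)phenyl]ethanone | CC(=O)c1c(O)cc(OC(C)(C)C=C)cc1OC | intermediate
5 | ortho-dienone, 4-acetyl-3-hydroxy-5-methoxy-2-(3-methylbut-2-en-1-yl)cyclohexa-3,5-dien-1-one (not isolated) | CC(=O)C1=C(O)C(CC=C(C)C)C(=O)C=C1OC | intermediate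
6 | 1-[2,4-dihydroxy-6-methoxy-3-(3-methylbut-2-en-1-yl)phenyl]ethanone | CC(=O)c1c(O)c(CC=C(C)C)c(O)cc1OC | intermediate
7 | 3-methylbut-2-enal | CC(C)=CC=O | starting material
8 | ortho-quinone methide, 4-acetyl-3-hydroxy-5-methoxy-6-(3-methylbut-2-en-1-ylidene)-2-(3-methylbut-2-en-1-yl)cyclohexa-2,4-dien-1-one (not isolated) | CC(=O)C1=C(OC)C(=CC=C(C)C)C(=O)C(CC=C(C)C)=C1O | intermediate
9 | 1-[7-hydroxy-5-methoxy-2,2-dimethyl-8-(3-methylbut-2-en-1-yl)-2H-chromen-6-yl]ethanone | CC(=O)c1c(O)c(CC=C(C)C)c2OC(C)(C)C=Cc2c1OC | intermediate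
10 | diethyl oxalate | CCOC(=O)C(=O)OCC | starting material
11 | diketo ester, ethyl 4-[7-hydroxy-5-methoxy-2,2-dimethyl-8-(3-methylbut-2-en-1-yl)-2H-chromen-6-yl]-2,4-dioxobutanoate (not isolated) | CCOC(=O)C(=O)CC(=O)c1c(O)c(CC=C(C)C)c2OC(C)(C)C=Cc2c1OC | intermediate
12 | ethyl 5-methoxy-8,8-dimethyl-10-(3-methylbut-2-en-1-yl)-4-oxo-4H,8H-pyrano[3,2-g]chromene-2-carboxylate | CCOC(=O)c1cc(=O)c2c(OC)c3C=CC(C)(C)Oc3c(CC=C(C)C)c2o1 | intermediate
13 | chromanone ester, ethyl 5-methoxy-8,8-dimethyl-10-(3-methylbut-2-en-1-yl)-4-oxo-3,4-dihydro-2H,8H-pyrano[3,2-g]chromene-2-carboxylate, epimerising at C2 (not isolated) | CCOC(=O)C1CC(=O)c2c(OC)c3C=CC(C)(C)Oc3c(CC=C(C)C)c2O1 | intermediate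
14 | ethyl (2R,4R)-4-hydroxy-5-methoxy-8,8-dimethyl-10-(3-methylbut-2-en-1-yl)-3,4-dihydro-2H,8H-pyrano[3,2-g]chromene-2-carboxylate (cis) | CCOC(=O)[C@H]1C[C@@H](O)c2c(OC)c3C=CC(C)(C)Oc3c(CC=C(C)C)c2O1 | intermediate
15 | ethyl (2R,4R)-4-{[tert-butyl(dimethyl)silyl]oxy}-5-methoxy-8,8-dimethyl-10-(3-methylbut-2-en-1-yl)-3,4-dihydro-2H,8H-pyrano[3,2-g]chromene-2-carboxylate | CCOC(=O)[C@H]1C[C@@H](O[Si](C)(C)C(C)(C)C)c2c(OC)c3C=CC(C)(C)Oc3c(CC=C(C)C)c2O1 | intermediate
16 | lithium dibromoenolate, lithium 2,2-dibromo-1-[(2R,4R)-4-silyloxychroman-2-yl]ethenolate with ring A as in 15 (not isolated) | [Li+].[O-]C(=C(Br)Br)[C@H]1C[C@@H](O[Si](C)(C)C(C)(C)C)c2c(OC)c3C=CC(C)(C)Oc3c(CC=C(C)C)c2O1 | intermediate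
17 | lithium ynolate, lithium 2-[(2R,4R)-4-silyloxychroman-2-yl]ethynolate with ring A as in 15 (not isolated) | [Li+].[O-]C#C[C@H]1C[C@@H](O[Si](C)(C)C(C)(C)C)c2c(OC)c3C=CC(C)(C)Oc3c(CC=C(C)C)c2O1 | intermediate
18 | tert-butyl{[(2R,4R)-5-methoxy-8,8-dimethyl-10-(3-methylbut-2-en-1-yl)-2-({[tri(propan-2-yl)silyl]oxy}ethynyl)-3,4-dihydro-2H,8H-pyrano[3,2-g]chromen-4-yl]oxy}dimethylsilane (key-step precursor) | CC(C)[Si](OC#C[C@H]1C[C@@H](O[Si](C)(C)C(C)(C)C)c2c(OC)c3C=CC(C)(C)Oc3c(CC=C(C)C)c2O1)(C(C)C)C(C)C | intermediate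
19 | 3-oxocyclobutanecarboxylic acid | O=C1CC(C1)C(=O)O | starting material
20 | 3-bromocyclobutan-1-one | O=C1CC(Br)C1 | intermediate
21 | cyclobut-2-en-1-one | O=C1C=CC1 | intermediate
22 | vinylketene, buta-1,3-dien-1-one (not isolated) | C=CC=C=O | intermediate
23 | vinylcyclobutenone, 4-ethenyl-2-[(2R,4R)-4-silyloxychroman-2-yl]-3-(triisopropylsilyloxy)cyclobut-2-en-1-one, ring CH configuration undefined (not isolated) | O=C1C(=C(O[Si](C(C)C)(C(C)C)C(C)C)C1C=C)[C@H]1C[C@@H](O[Si](C)(C)C(C)(C)C)c2c(OC)c3C=CC(C)(C)Oc3c(CC=C(C)C)c2O1 | intermediate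
24 | dienylketene, (3E)-2-[(2R,4R)-4-silyloxychroman-2-yl]-3-(triisopropylsilyloxy)hexa-1,3,5-trien-1-one (not isolated) | C=C/C=C(/O[Si](C(C)C)(C(C)C)C(C)C)C(=C=O)[C@H]1C[C@@H](O[Si](C)(C)C(C)(C)C)c2c(OC)c3C=CC(C)(C)Oc3c(CC=C(C)C)c2O1 | intermediate
25 | cyclohexadienone, 2-[(2R,4R)-4-silyloxychroman-2-yl]-3-(triisopropylsilyloxy)cyclohexa-2,4-dien-1-one (not isolated) | O=C1CC=CC(O[Si](C(C)C)(C(C)C)C(C)C)=C1[C@H]1C[C@@H](O[Si](C)(C)C(C)(C)C)c2c(OC)c3C=CC(C)(C)Oc3c(CC=C(C)C)c2O1 | intermediate
26 | 2-[(2R,4R)-4-{[tert-butyl(dimethyl)silyl]oxy}-5-methoxy-8,8-dimethyl-10-(3-methylbut-2-en-1-yl)-3,4-dihydro-2H,8H-pyrano[3,2-g]chromen-2-yl]-3-{[tri(propan-2-yl)silyl]oxy}phenol (key-step product) | CC(C)[Si](Oc1cccc(O)c1[C@H]1C[C@@H](O[Si](C)(C)C(C)(C)C)c2c(OC)c3C=CC(C)(C)Oc3c(CC=C(C)C)c2O1)(C(C)C)C(C)C | intermediate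
27 | 2-[(2R,4R)-4-hydroxy-5-methoxy-8,8-dimethyl-10-(3-methylbut-2-en-1-yl)-3,4-dihydro-2H,8H-pyrano[3,2-g]chromen-2-yl]benzene-1,3-diol | Oc1cccc(O)c1[C@H]1C[C@@H](O)c2c(OC)c3C=CC(C)(C)Oc3c(CC=C(C)C)c2O1 | intermediate
28 | keto diphenol, (2R)-2-(2,6-dihydroxyphenyl)-5-methoxy-8,8-dimethyl-10-(3-methylbut-2-en-1-yl)-2,3-dihydro-4H,8H-pyrano[3,2-g]chromen-4-one (not isolated) | O=C1C[C@H](c2c(O)cccc2O)Oc2c(CC=C(C)C)c3OC(C)(C)C=Cc3c(OC)c12 | intermediate
29 | CNP0170313.2, (2R,4R)-4,2'-epoxy-4,6'-dihydroxy-5-methoxy-8-prenylflavan with a 2,2-dimethylpyran fused at C6/C7 through O7 (bridged hemiketal) | COc1c2c(c(CC=C(C)C)c3c1[C@@]1(O)C[C@@H](O3)c3c(O)cccc3O1)OC(C)(C)C=C2 | target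

**Step count.** Total: 13 steps (11 in the main line and 2 for cyclobutenone). Longest linear sequence: 11 steps, from 1 to 29 through steps 1–8 and 11–13.

**Steps most likely to fail**

Step 11 (benzannulation). Cyclobutenone may polymerise faster than it opens to the ketene. The propargylic C2–O1 bond of the ynol ether may ionise on heating. Once the ortho phenol exists, C2 may epimerise through reversible opening to an ortho-quinone methide. In that case ring B would be brought in preformed by flavonoid chemistry, setting out from acetophenone 9. 2,6-Dihydroxybenzaldehyde is bis-allylated (allyl bromide, K2CO3, DMF) to 2,6-bis(prop-2-en-1-yloxy)benzaldehyde F1. Claisen–Schmidt condensation of 9 with F1 (KOH, EtOH, rt) should give the (E)-2'-hydroxychalcone F2. NaOAc in refluxing EtOH closes it by oxa-Michael addition to the racemic flavanone F3. Transfer hydrogenation under dynamic kinetic resolution (RuCl[(R,R)-TsDPEN](p-cymene), HCO2H, DBU, MeCN) should give the cis-(2R,4R)-flavan-4-ol bis(allyl ether) F4. Pd(PPh3)4 and morpholine in THF remove both allyl groups and deliver triol 27, where the route is rejoined at step 13.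

Step 8 (ester to silyloxyalkyne). The amide base may deprotonate C2 in competition with addition of LiCHBr2, which would epimerise it. The ynolate may expel the ring A aryloxide from C2. Silylation may go to carbon. The fallback sets out from ester 15 and makes the same ynolate by acetylide oxidation instead of carbenoid rearrangement. DIBAL-H in CH2Cl2 at −78 °C gives the (2R,4R)-4-silyloxychroman-2-carbaldehyde F5. Ohira–Bestmann homologation (dimethyl (1-diazo-2-oxopropyl)phosphonate, K2CO3, MeOH, 0 °C) gives the terminal alkyne F6. n-BuLi in THF at −78 °C gives the lithium acetylide F7, which is oxidised with LiOOt-Bu (from t-BuOOH and LiHMDS) to ynolate 17 and silylated with TIPSOTf, returning to the route at 18.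

Step 6 (tandem asymmetric reduction). Reduction of the hindered, electron-rich ketone may stall. The ring-opened enone that mediates racemisation may be intercepted by hydride. Cis selectivity may be poor. The fallback sets out from chromone ester 12 and separates the two stereocentres. Copper hydride conjugate reduction (Cu(OAc)2, DTBM-SEGPHOS in the antipode that delivers 2R, (EtO)2MeSiH, t-BuOH, toluene, 0 °C) sets C2 under ligand control and, after neutral work-up, gives the (2R)-chromanone ester F8. Luche reduction (NaBH4, CeCl3·7H2O, MeOH, −78 °C) then adds hydride axially under substrate control to the 2,4-cis alcohol, returning to the route at 14.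

**Further compounds**

F1 | step 11 | 2,6-bis(prop-2-en-1-yloxy)benzaldehyde | C=CCOc1cccc(OCC=C)c1C=O
F2 | step 11 | (E)-3-[2,6-bis(prop-2-en-1-yloxy)phenyl]-1-[7-hydroxy-5-methoxy-2,2-dimethyl-8-(3-methylbut-2-en-1-yl)-2H-chromen-6-yl]prop-2-en-1-one | C=CCOc1cccc(OCC=C)c1/C=C/C(=O)c1c(O)c(CC=C(C)C)c2OC(C)(C)C=Cc2c1OC
F3 | step 11 | racemic 2-[2,6-bis(prop-2-en-1-yloxy)phenyl]-5-methoxy-8,8-dimethyl-10-(3-methylbut-2-en-1-yl)-2,3-dihydro-4H,8H-pyrano[3,2-g]chromen-4-one | C=CCOc1cccc(OCC=C)c1C1CC(=O)c2c(OC)c3C=CC(C)(C)Oc3c(CC=C(C)C)c2O1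
F4 | step 11 | (2R,4R)-2-[2,6-bis(prop-2-en-1-yloxy)phenyl]-5-methoxy-8,8-dimethyl-10-(3-methylbut-2-en-1-yl)-3,4-dihydro-2H,8H-pyrano[3,2-g]chromen-4-ol | C=CCOc1cccc(OCC=C)c1[C@H]1C[C@@H](O)c2c(OC)c3C=CC(C)(C)Oc3c(CC=C(C)C)c2O1
F5 | step 8 | (2R,4R)-4-{[tert-butyl(dimethyl)silyl]oxy}-5-methoxy-8,8-dimethyl-10-(3-methylbut-2-en-1-yl)-3,4-dihydro-2H,8H-pyrano[3,2-g]chromene-2-carbaldehyde | O=C[C@H]1C[C@@H](O[Si](C)(C)C(C)(C)C)c2c(OC)c3C=CC(C)(C)Oc3c(CC=C(C)C)c2O1
F6 | step 8 | tert-butyl{[(2R,4R)-2-ethynyl-5-methoxy-8,8-dimethyl-10-(3-methylbut-2-en-1-yl)-3,4-dihydro-2H,8H-pyrano[3,2-g]chromen-4-yl]oxy}dimethylsilane | C#C[C@H]1C[C@@H](O[Si](C)(C)C(C)(C)C)c2c(OC)c3C=CC(C)(C)Oc3c(CC=C(C)C)c2O1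
F7 | step 8 | lithium acetylide of F6 | [Li+].[C-]#C[C@H]1C[C@@H](O[Si](C)(C)C(C)(C)C)c2c(OC)c3C=CC(C)(C)Oc3c(CC=C(C)C)c2O1
F8 | step 6 | ethyl (2R)-5-methoxy-8,8-dimethyl-10-(3-methylbut-2-en-1-yl)-4-oxo-3,4-dihydro-2H,8H-pyrano[3,2-g]chromene-2-carboxylate | CCOC(=O)[C@H]1CC(=O)c2c(OC)c3C=CC(C)(C)Oc3c(CC=C(C)C)c2O1
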